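**Plan**

- Retrosynthesis: the C9 alcohol is taken back to an ethyl ester, with the ring A glycerol-2-yl diol masked as an acetonide and the ring B propanol as a TBS ether. The C7–H bond is then cut to the C7 aryl ketone, the C8–O bond to ring B to a diazo β-keto ester plus a phenol, the C8–C9 bond to diethyl carbonate, and the ring A O–CH bond to acetovanillone.
- Forward: no ring is formed. The ring A chain is built (Mitsunobu ether, Claisen condensation, diazo transfer), the ring B phenol is prepared (hydroboration, silylation), and the halves are joined at C8–O by carbenoid O–H insertion.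
- Enabling feature: C8 lies between the C7 ketone on ring A and the C9 ester and carries the ring B aryloxy oxygen, so C8–H is acidic and C8 racemises while the aryl ketone is reduced.
- Stereochemistry: both centres arise in one step, transfer hydrogenation with RuCl(p-cymene)[(S,S)-TsDPEN] under dynamic kinetic resolution. This should give the syn (7R) hydroxy ester, which becomes the (7R,8R) threo triol on ester reduction.

Key step: step 7

Remark: locants follow the neolignan convention (C7 benzylic carbinol on ring A, C8 the carbon bearing the ring B aryloxy group, C9 the hydroxymethyl carbon); the target SMILES is read as (7R,8R), the threo isomer.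
Remark: organoborane 8 is drawn with its phenol free; any O–B bond formed with excess 9-BBN is assumed to be hydrolysed in the oxidative work-up.

**Route**

Step 1
Reactants: 1 acetovanillone; 2 2,2-dimethyl-1,3-dioxan-5-ol
Product: 3 1-{4-[(2,2-dimethyl-1,3-dioxan-5-yl)oxy]-3-methoxyphenyl}ethan-1-one
Conditions: PPh3, DIAD, THF, 0 °C to rt
Reagents that add atoms: none
Why: Mitsunobu etherification, in which the phenol of 1 (acidified by the para acetyl group) should displace the oxyphosphonium of 2 at a ring carbon that is not stereogenic, under neutral conditions that leave the acetonide intact.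

Step 2
Reactants: 3 1-{4-[(2,2-dimethyl-1,3-dioxan-5-yl)oxy]-3-methoxyphenyl}ethan-1-one; 4 diethyl carbonate
Product: 5 ethyl 3-{4-[(2,2-dimethyl-1,3-dioxan-5-yl)oxy]-3-methoxyphenyl}-3-oxopropanoate
Conditions: NaH, THF, reflux; then AcOH
Reagents that add atoms: none
Why: crossed Claisen condensation of the methyl ketone enolate with the non-enolisable carbonate, driven by deprotonation of the β-keto ester formed, with a base-stable acetonide and a weakly acidic quench.

Step 3
Reactants: 5 ethyl 3-{4-[(2,2-dimethyl-1,3-dioxan-5-yl)oxy]-3-methoxyphenyl}-3-oxopropanoate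
Product: 6 ethyl 2-diazo-3-{4-[(2,2-dimethyl-1,3-dioxan-5-yl)oxy]-3-methoxyphenyl}-3-oxopropanoate
Conditions: p-ABSA, Et3N, MeCN, 0 °C to rt
Reagents that add atoms: 4-acetamidobenzenesulfonyl azide (p-ABSA), CC(=O)Nc1ccc(cc1)S(=O)(=O)N=[N+]=[N-]
Why: Regitz diazo transfer to the doubly activated methylene, a mild amine-mediated reaction that touches neither the acetonide nor the aryl ethers.

Step 4
Reactants: 7 4-allyl-2,6-dimethoxyphenol
Product: 9 4-(3-hydroxypropyl)-2,6-dimethoxyphenol, via organoborane 8 (not isolated)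
Conditions: 9-BBN (2.5 equiv), THF, 0 °C to rt; then NaOH, H2O2, 0 °C
Reagents that add atoms: 9-BBN, B1C2CCCC1CCC2 (its boron and ring are carried in 8 only); hydrogen peroxide, OO (oxygen of the new hydroxyl)
Why: anti-Markovnikov hydroboration–oxidation, in which the bulky borane should place boron on the terminal carbon, the excess covers the phenolic O–H, and cold alkaline peroxide replaces boron by hydroxyl.

Step 5
Reactants: 9 4-(3-hydroxypropyl)-2,6-dimethoxyphenol
Product: 10 4-{3-[(tert-butyldimethylsilyl)oxy]propyl}-2,6-dimethoxyphenol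
Conditions: TBSCl (1.05 equiv), imidazole, CH2Cl2, 0 °C
Reagents that add atoms: tert-butyldimethylsilyl chloride, CC(C)(C)[Si](C)(C)Cl
Why: chemoselective silylation, in which the unhindered primary alcohol should react with one equivalent of silyl chloride well before the phenol, which is flanked by and hydrogen-bonded to two methoxy groups.

Step 6
Reactants: 6 ethyl 2-diazo-3-{4-[(2,2-dimethyl-1,3-dioxan-5-yl)oxy]-3-methoxyphenyl}-3-oxopropanoate; 10 4-{3-[(tert-butyldimethylsilyl)oxy]propyl}-2,6-dimethoxyphenol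
Product: 11 ethyl (2RS)-2-(4-{3-[(tert-butyldimethylsilyl)oxy]propyl}-2,6-dimethoxyphenoxy)-3-{4-[(2,2-dimethyl-1,3-dioxan-5-yl)oxy]-3-methoxyphenyl}-3-oxopropanoate
Conditions: Rh2(OAc)4 (2 mol%), toluene, 80 °C, slow addition of 6
Reagents that add atoms: none
Why: rhodium carbenoid O–H insertion, in which the electrophilic carbenoid from 6 is captured by the phenol oxygen (the only O–H present) and a proton shift gives the C8–O ether as a racemate, which is all the next step requires.

Step 7
Reactants: 11 ethyl (2RS)-2-(4-{3-[(tert-butyldimethylsilyl)oxy]propyl}-2,6-dimethoxyphenoxy)-3-{4-[(2,2-dimethyl-1,3-dioxan-5-yl)oxy]-3-methoxyphenyl}-3-oxopropanoate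
Product: 12 ethyl (2S,3R)-2-(4-{3-[(tert-butyldimethylsilyl)oxy]propyl}-2,6-dimethoxyphenoxy)-3-{4-[(2,2-dimethyl-1,3-dioxan-5-yl)oxy]-3-methoxyphenyl}-3-hydroxypropanoate
Conditions: RuCl(p-cymene)[(S,S)-TsDPEN] (2 mol%), HCO2H/Et3N (5:2), CH2Cl2, 30 °C
Reagents that add atoms: none
Why: Noyori–Ikariya asymmetric transfer hydrogenation under dynamic kinetic resolution, in which formic acid turns the ruthenium amide into the ruthenium hydride (CO2 is lost) and the hydride on Ru and the proton on N–H pass to the C7 carbonyl through a six-membered outer-sphere transition state. The closest known reaction is the same catalyst system on α-alkoxy β-keto esters with aryl ketones, which gives syn α-alkoxy β-hydroxy esters; the present case differs only in the size of the α-oxygen substituent. No ring closes. C7 is set by the catalyst: the CH/π contact between the p-cymene ligand and ring A places the aryl group next to the arene, so the (S,S) ligand should deliver hydride to the face that turns acetophenone into (S)-1-phenylethanol, which reads 7R here because C8 outranks the aryl group. C8 is set by kinetic selection: Et3N interconverts the two C8 enantiomers through the enol of the C7/C9 dicarbonyl unit, and only the enantiomer whose aryloxy and ester groups fit that transition state is reduced quickly, leading to the syn (2S,3R) ester. The step needs ketone-over-ester chemoselectivity (inherent to this catalyst) and high syn and enantioselectivity, which rest on the acidity of C8–H keeping racemisation faster than reduction, while the silyl ether and acetonide should tolerate the amine-buffered anhydrous medium.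

Step 8
Reactants: 12 ethyl (2S,3R)-2-(4-{3-[(tert-butyldimethylsilyl)oxy]propyl}-2,6-dimethoxyphenoxy)-3-{4-[(2,2-dimethyl-1,3-dioxan-5-yl)oxy]-3-methoxyphenyl}-3-hydroxypropanoate
Product: 13 (1R,2R)-2-(4-{3-[(tert-butyldimethylsilyl)oxy]propyl}-2,6-dimethoxyphenoxy)-1-{4-[(2,2-dimethyl-1,3-dioxan-5-yl)oxy]-3-methoxyphenyl}propane-1,3-diol
Conditions: LiBH4, THF, 0 °C to rt; aqueous work-up
Reagents that add atoms: none
Why: borohydride reduction of the α-aryloxy β-hydroxy ester to the C9 primary alcohol, with a weakly basic hydride that should not epimerise C8 or cause retro-aldol cleavage; the C8 descriptor changes from S to R only through the change in CIP priorities.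

Step 9
Reactants: 13 (1R,2R)-2-(4-{3-[(tert-butyldimethylsilyl)oxy]propyl}-2,6-dimethoxyphenoxy)-1-{4-[(2,2-dimethyl-1,3-dioxan-5-yl)oxy]-3-methoxyphenyl}propane-1,3-diol
Product: 15 (1R,2R)-1-{4-[(1,3-dihydroxypropan-2-yl)oxy]-3-methoxyphenyl}-2-[4-(3-hydroxypropyl)-2,6-dimethoxyphenoxy]propane-1,3-diol, via desilylated acetonide triol 14 (not isolated)
Conditions: AcOH/THF/H2O (3:1:1), rt then 45 °C
Reagents that add atoms: none
Why: acid hydrolysis of the primary silyl ether (expected first, at rt) and then of the isopropylidene ketal in aqueous acetic acid, which is too weak to ionise the C7 benzylic alcohol and gives only volatile by-products beside the polar pentaol.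

**Compound list**

1 | acetovanillone | COc1cc(C(C)=O)ccc1O | starting material
2 | 2,2-dimethyl-1,3-dioxan-5-ol | CC1(C)OCC(O)CO1 | starting material
3 | 1-{4-[(2,2-dimethyl-1,3-dioxan-5-yl)oxy]-3-methoxyphenyl}ethan-1-one | COc1cc(C(C)=O)ccc1OC1COC(C)(C)OC1 | intermediate
4 | diethyl carbonate | CCOC(=O)OCC | starting material
5 | ethyl 3-{4-[(2,2-dimethyl-1,3-dioxan-5-yl)oxy]-3-methoxyphenyl}-3-oxopropanoate | COc1cc(C(=O)CC(=O)OCC)ccc1OC1COC(C)(C)OC1 | intermediate
6 | ethyl 2-diazo-3-{4-[(2,2-dimethyl-1,3-dioxan-5-yl)oxy]-3-methoxyphenyl}-3-oxopropanoate | COc1cc(C(=O)C(=[N+]=[N-])C(=O)OCC)ccc1OC1COC(C)(C)OC1 | intermediate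
7 | 4-allyl-2,6-dimethoxyphenol | C=CCc1cc(OC)c(O)c(OC)c1 | starting material
8 | 4-[3-(9-borabicyclo[3.3.1]nonan-9-yl)propyl]-2,6-dimethoxyphenol | COc1cc(CCCB2C3CCCC2CCC3)cc(OC)c1O | intermediate
9 | 4-(3-hydroxypropyl)-2,6-dimethoxyphenol | COc1cc(CCCO)cc(OC)c1O | intermediate
10 | 4-{3-[(tert-butyldimethylsilyl)oxy]propyl}-2,6-dimethoxyphenol | COc1cc(CCCO[Si](C)(C)C(C)(C)C)cc(OC)c1O | intermediate
11 | ethyl (2RS)-2-(4-{3-[(tert-butyldimethylsilyl)oxy]propyl}-2,6-dimethoxyphenoxy)-3-{4-[(2,2-dimethyl-1,3-dioxan-5-yl)oxy]-3-methoxyphenyl}-3-oxopropanoate (racemic, C8 labile) | COc1cc(C(=O)C(C(=O)OCC)Oc2c(OC)cc(CCCO[Si](C)(C)C(C)(C)C)cc2OC)ccc1OC1COC(C)(C)OC1 | intermediate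
12 | ethyl (2S,3R)-2-(4-{3-[(tert-butyldimethylsilyl)oxy]propyl}-2,6-dimethoxyphenoxy)-3-{4-[(2,2-dimethyl-1,3-dioxan-5-yl)oxy]-3-methoxyphenyl}-3-hydroxypropanoate (syn) | COc1cc([C@@H](O)[C@@H](C(=O)OCC)Oc2c(OC)cc(CCCO[Si](C)(C)C(C)(C)C)cc2OC)ccc1OC1COC(C)(C)OC1 | intermediate
13 | (1R,2R)-2-(4-{3-[(tert-butyldimethylsilyl)oxy]propyl}-2,6-dimethoxyphenoxy)-1-{4-[(2,2-dimethyl-1,3-dioxan-5-yl)oxy]-3-methoxyphenyl}propane-1,3-diol | COc1cc([C@@H](O)[C@@H](CO)Oc2c(OC)cc(CCCO[Si](C)(C)C(C)(C)C)cc2OC)ccc1OC1COC(C)(C)OC1 | intermediate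
14 | (1R,2R)-1-{4-[(2,2-dimethyl-1,3-dioxan-5-yl)oxy]-3-methoxyphenyl}-2-[4-(3-hydroxypropyl)-2,6-dimethoxyphenoxy]propane-1,3-diol | COc1cc([C@@H](O)[C@@H](CO)Oc2c(OC)cc(CCCO)cc2OC)ccc1OC1COC(C)(C)OC1 | intermediate
15 | (1R,2R)-1-{4-[(1,3-dihydroxypropan-2-yl)oxy]-3-methoxyphenyl}-2-[4-(3-hydroxypropyl)-2,6-dimethoxyphenoxy]propane-1,3-diol | COc1cc([C@@H](O)[C@@H](CO)Oc2c(OC)cc(CCCO)cc2OC)ccc1OC(CO)CO | target

**Step count**

Total steps: 9. Longest linear sequence: 7 (steps 1, 2, 3, 6, 7, 8, 9, from acetovanillone).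

**Steps most likely to fail**

Step 7. The large 2,6-dimethoxyaryloxy group may weaken the discrimination between the two C8 enantiomers in the hydride-transfer transition state, eroding the syn selectivity. Alternatively, enolisation at C8 may fall behind reduction, so that the process degrades to a plain kinetic resolution. The fallback makes the C7–C8 bond by an auxiliary-controlled syn aldol reaction instead. It sets out from phenol 10 and alcohol 2. Phenol 10 would be O-alkylated with (S)-4-benzyl-3-(chloroacetyl)oxazolidin-2-one (K2CO3, NaI, acetone) to give (S)-4-benzyl-3-[2-(4-{3-[(tert-butyldimethylsilyl)oxy]propyl}-2,6-dimethoxyphenoxy)acetyl]oxazolidin-2-one F1. Vanillin would be etherified with 2 under the Mitsunobu conditions of step 1 to give 4-[(2,2-dimethyl-1,3-dioxan-5-yl)oxy]-3-methoxybenzaldehyde F2. Boron-mediated aldol addition of F1 to F2 (Bu2BOTf, iPr2NEt, CH2Cl2, −78 °C) should proceed through the Z enolate and a Zimmerman–Traxler chair to give the (2S,3R) syn adduct (S)-4-benzyl-3-[(2S,3R)-2-aryloxy-3-aryl-3-hydroxypropanoyl]oxazolidin-2-one F3. Reductive removal of the auxiliary with LiBH4 then comes back to the route at diol 13.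

Step 6. The carbenoid may be diverted before the hindered phenol captures it: Wolff rearrangement at 80 °C, capture by ether oxygens or trace water, or attack on the electron-rich ring B. The fallback forms the C8–O bond by ionic substitution and sets out from β-keto ester 5. Bromination with NBS (CH2Cl2, 0 °C) would give ethyl 2-bromo-3-{4-[(2,2-dimethyl-1,3-dioxan-5-yl)oxy]-3-methoxyphenyl}-3-oxopropanoate F4. Displacement of bromide by the phenoxide of 10 (K2CO3, acetone, rt) comes back to the route at keto ester 11.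

Step 1. Displacement at the dioxane CH, which is flanked by two C–O bonds, may be slow, so that alkylation of the hydrazide by-product or elimination competes. The fallback forms the aryl ether by nucleophilic aromatic substitution and sets out from alcohol 2. Its sodium alkoxide (NaH, DMF, 0 °C to rt) would displace fluoride from 4-fluoro-3-methoxybenzonitrile to give 4-[(2,2-dimethyl-1,3-dioxan-5-yl)oxy]-3-methoxybenzonitrile F5. Addition of MeMgBr (THF, 0 °C to rt) and aqueous quench would give 1-{4-[(2,2-dimethyl-1,3-dioxan-5-yl)oxy]-3-methoxyphenyl}ethan-1-imine F6. Its hydrolysis in cold dilute aqueous citric acid comes back to the route at ketone 3.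

Further compounds
F1 | step 7 | (S)-4-benzyl-3-[2-(4-{3-[(tert-butyldimethylsilyl)oxy]propyl}-2,6-dimethoxyphenoxy)acetyl]oxazolidin-2-one | COc1cc(CCCO[Si](C)(C)C(C)(C)C)cc(OC)c1OCC(=O)N1[C@@H](Cc2ccccc2)COC1=O
F2 | step 7 | 4-[(2,2-dimethyl-1,3-dioxan-5-yl)oxy]-3-methoxybenzaldehyde | COc1cc(C=O)ccc1OC1COC(C)(C)OC1
F3 | step 7 | (S)-4-benzyl-3-[(2S,3R)-2-(4-{3-[(tert-butyldimethylsilyl)oxy]propyl}-2,6-dimethoxyphenoxy)-3-{4-[(2,2-dimethyl-1,3-dioxan-5-yl)oxy]-3-methoxyphenyl}-3-hydroxypropanoyl]oxazolidin-2-one | COc1cc([C@@H](O)[C@@H](C(=O)N2[C@@H](Cc3ccccc3)COC2=O)Oc2c(OC)cc(CCCO[Si](C)(C)C(C)(C)C)cc2OC)ccc1OC1COC(C)(C)OC1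
F4 | step 6 | ethyl 2-bromo-3-{4-[(2,2-dimethyl-1,3-dioxan-5-yl)oxy]-3-methoxyphenyl}-3-oxopropanoate | COc1cc(C(=O)C(Br)C(=O)OCC)ccc1OC1COC(C)(C)OC1
F5 | step 1 | 4-[(2,2-dimethyl-1,3-dioxan-5-yl)oxy]-3-methoxybenzonitrile | COc1cc(C#N)ccc1OC1COC(C)(C)OC1
F6 | step 1 | 1-{4-[(2,2-dimethyl-1,3-dioxan-5-yl)oxy]-3-methoxyphenyl}ethan-1-imine | COc1cc(C(C)=N)ccc1OC1COC(C)(C)OC1
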